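**Retrosynthetic overview**
- Target ⇐ chemoselective ozonolysis of a tetrasubstituted C11=C15 cyclopentene that masks the 11,15-diketone, so no ketone exists before the last step.
- C5=C6 Z-alkene and free 9-OH ⇐ Wittig reaction of a cis-fused bicyclic lactol (C6) with the C1–C5 ylide.
- Masking cyclopentene (C12–C13 bond, C12 stereocentre, loss of the formyl carbon) ⇐ new carbene-catalysed decarboxylative homoenolate [3+2] annulation of a bicyclic enal acetal with oct-1-en-3-one.
- Bicyclic enal lactol (C8, C9) ⇐ L-proline-catalysed aldol dimerisation/condensation of succinaldehyde.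
- Ring order: cyclopentene core and lactol ring together (step 1), masking cyclopentene (step 3), lactol ring opened (step 5), masking ring cleaved (step 6).

Assumption: succinaldehyde is bought and freshly distilled; atom labels C1–C20 follow prostaglandin numbering.
Assumption: the lactol/acetal carbon C6 of the bicyclic and tricyclic intermediates is an anomeric mixture, drawn as the exo (R) anomer; it disappears in step 5.

**Step 1**
Reactants: 1 succinaldehyde (two molecules)
Product: 3 (2R,3aR,6aS)-2-hydroxy-3,3a,6,6a-tetrahydro-2H-cyclopenta[b]furan-5-carbaldehyde, via (3S,4S)-3-formyl-4-hydroxyheptanedial 2 (not isolated)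
Conditions: L-proline (2 mol%), THF, rt; then [Bn2NH2][OCOCF3] (2 mol%), rt
Reagents that add atoms: none
Why: L-proline-catalysed direct asymmetric aldol reaction in which the enamine of one succinaldehyde adds to a second through the hydrogen-bonded anti transition state, setting C8 (R) and C9 (S), after which the ammonium salt drives the intramolecular aldol condensation (C11 onto the C12 aldehyde) and the 9-OH closes onto the C6 aldehyde as a cis-fused lactol.

**Step 2**
Reactants: 3 (2R,3aR,6aS)-2-hydroxy-3,3a,6,6a-tetrahydro-2H-cyclopenta[b]furan-5-carbaldehyde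
Product: 4 (2R,3aR,6aS)-2-methoxy-3,3a,6,6a-tetrahydro-2H-cyclopenta[b]furan-5-carbaldehyde
Conditions: MeOH, Amberlyst 15, MgSO4, CH2Cl2, rt
Reagents that add atoms: methanol, CO
Why: Acid-catalysed acetalisation (Fischer glycosidation type) through the cyclic oxocarbenium ion removes the free OH and latent aldehyde that would intercept the carbene catalyst or the acyl azolium in step 3, and creates no stereocentre that matters.

**Step 3**
Reactants: 4 (2R,3aR,6aS)-2-methoxy-3,3a,6,6a-tetrahydro-2H-cyclopenta[b]furan-5-carbaldehyde; 5 oct-1-en-3-one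
Product: 7 (1R,2R,4R,6S)-4-methoxy-9-pentyl-5-oxatricyclo[6.3.0.0^{2,6}]undec-8-ene, via fused β-lactone 6 (not isolated)
Conditions: 1,3-dimesitylimidazolium chloride (10 mol%), DBU (20 mol%), THF, 40 °C, slow addition of 5; then PhMe, 110 °C
Reagents that add atoms: none
Why: Proposed new method: the N-heterocyclic carbene adds to the enal to give a Breslow-type homoenolate whose nucleophilic C12 attacks the terminal carbon of 5 on the convex face anti to the fused tetrahydrofuran ring (forming C12–C13 and setting C12 trans to C7), the azolium enol at C11 then closes onto the C15 ketone (intramolecular aldol), the alkoxide acylates to release the carbene as β-lactone 6, and thermal [2+2] cycloreversion expels the former formyl carbon as CO2 to leave the C11=C15 alkene as a base-stable mask of the 1,5-diketone; the closest known reaction type is the carbene-catalysed decarboxylative homoenolate [3+2] annulation of β-aryl enals with chalcones to cyclopentenes, not yet shown for an α,β-disubstituted cyclic enal or a simple alkyl vinyl ketone.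

**Step 4**
Reactants: 7 (1R,2R,4R,6S)-4-methoxy-9-pentyl-5-oxatricyclo[6.3.0.0^{2,6}]undec-8-ene
Product: 8 (1R,2R,4R,6S)-9-pentyl-5-oxatricyclo[6.3.0.0^{2,6}]undec-8-en-4-ol
Conditions: AcOH–THF–H2O (3:1:1), 40 °C
Reagents that add atoms: water, O
Why: Mild acid hydrolysis of the furanoside-type methyl acetal through the oxocarbenium ion is orders of magnitude faster than protonation of the tetrasubstituted alkene, so the lactol is freed without alkene migration or loss of C12.

**Step 5**
Reactants: 8 (1R,2R,4R,6S)-9-pentyl-5-oxatricyclo[6.3.0.0^{2,6}]undec-8-en-4-ol; 9 (4-carboxybutyl)triphenylphosphonium bromide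
Product: 10 (Z)-7-[(1R,2S,6aR)-2-hydroxy-4-pentyl-1,2,3,5,6,6a-hexahydropentalen-1-yl]hept-5-enoic acid
Conditions: KOtBu, THF, 0 °C to rt; then aq. HCl to pH 4
Reagents that add atoms: none
Why: Wittig olefination of the ring-opened hydroxy-aldehyde form of the lactol with the non-stabilised ylide gives the Z-alkene under kinetic control and frees the 9-OH, while the tetrasubstituted alkene and C12–H are inert to ylide and KOtBu because no carbonyl group is present.

**Step 6**
Reactants: 10 (Z)-7-[(1R,2S,6aR)-2-hydroxy-4-pentyl-1,2,3,5,6,6a-hexahydropentalen-1-yl]hept-5-enoic acid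
Product: 12 (Z)-7-[(1R,2R,5S)-5-hydroxy-3-oxo-2-(3-oxooctyl)cyclopentyl]hept-5-enoic acid (13,14-dihydro-15-keto-PGD2), via secondary ozonide 11 (not isolated)
Conditions: O3 (1.0 equiv, titrated CH2Cl2 solution), CH2Cl2, −78 °C; then PPh3, −78 °C to rt
Reagents that add atoms: ozone, [O-][O+]=O
Why: Ozonolysis in which the electron-rich, strained tetrasubstituted C11=C15 alkene is expected to react with electrophilic ozone faster than the Z-1,2-disubstituted C5=C6 alkene (a modest rate margin), so one equivalent of ozone and PPh3 reduction unveil both ketones under neutral conditions that leave the β-hydroxy ketone and the already trans C12 centre untouched.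

**Compound list**
1 | succinaldehyde (butanedial) | O=CCCC=O | starting material
2 | (3S,4S)-3-formyl-4-hydroxyheptanedial (open form of the aldol dimer, present as its lactols) | O=CC[C@H](C=O)[C@@H](O)CCC=O | intermediate
3 | (2R,3aR,6aS)-2-hydroxy-3,3a,6,6a-tetrahydro-2H-cyclopenta[b]furan-5-carbaldehyde | O=CC1=C[C@H]2C[C@H](O)O[C@H]2C1 | intermediate
4 | (2R,3aR,6aS)-2-methoxy-3,3a,6,6a-tetrahydro-2H-cyclopenta[b]furan-5-carbaldehyde | O=CC1=C[C@H]2C[C@H](OC)O[C@H]2C1 | intermediate
5 | oct-1-en-3-one | C=CC(=O)CCCCC | starting material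
6 | fused β-lactone: oxetan-2-one spanning the new C11–C15 bond (carbonyl carbon on C11, ring oxygen on C15, which also bears pentyl), on the face of H-12, acetal as in 7 | CCCCC[C@@]12OC(=O)[C@@]13C[C@@H]4O[C@@H](OC)C[C@@H]4[C@H]3CC2 | intermediate
7 | (1R,2R,4R,6S)-4-methoxy-9-pentyl-5-oxatricyclo[6.3.0.0^{2,6}]undec-8-ene (C11=C15 alkene; 6R,8R,9S,12R in prostaglandin numbering) | CCCCCC1=C2C[C@@H]3O[C@@H](OC)C[C@@H]3[C@H]2CC1 | intermediate
8 | (1R,2R,4R,6S)-9-pentyl-5-oxatricyclo[6.3.0.0^{2,6}]undec-8-en-4-ol | CCCCCC1=C2C[C@@H]3O[C@@H](O)C[C@@H]3[C@H]2CC1 | intermediate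
9 | (4-carboxybutyl)triphenylphosphonium bromide | OC(=O)CCCC[P+](c1ccccc1)(c1ccccc1)c1ccccc1.[Br-] | starting material
10 | (Z)-7-[(1R,2S,6aR)-2-hydroxy-4-pentyl-1,2,3,5,6,6a-hexahydropentalen-1-yl]hept-5-enoic acid | CCCCCC1=C2C[C@H](O)[C@H](C/C=C\CCCC(=O)O)[C@H]2CC1 | intermediate
11 | secondary ozonide of 10: 1,2,4-trioxolane whose carbons are C11 and C15 (C11–C15 bond cleaved), one diastereomer drawn | CCCCC[C@@]12CC[C@@H]3[C@@H](C/C=C\CCCC(=O)O)[C@@H](O)C[C@]3(OO1)O2 | intermediate
12 | (Z)-7-[(1R,2R,5S)-5-hydroxy-3-oxo-2-(3-oxooctyl)cyclopentyl]hept-5-enoic acid (13,14-dihydro-15-keto-PGD2) | CCCCCC(=O)CC[C@H]1C(=O)C[C@H](O)[C@@H]1C/C=C\CCCC(=O)O | target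

**Step count and risks**
Total steps: 6. Longest linear sequence: 6 steps (1 to 12); 5 and 9 are purchased.

Step 1 is the first of the three steps most likely to fail: oligomerisation of 1 competes with dimerisation and keeps the yield low (roughly 15–30%). The fallback sets out from 1 and comes back at 2. Compound 1 is mono-protected with ethylene glycol (TsOH cat., statistical, unreacted 1 recycled) to 3-(1,3-dioxolan-2-yl)propanal F1. L-proline-catalysed self-aldol of F1 can then give only the anti dimer (2S,3S)-5-(1,3-dioxolan-2-yl)-2-(1,3-dioxolan-2-ylmethyl)-3-hydroxypentanal F2, because the second aldehyde of each partner is masked. Aqueous TFA unmasks both acetals to give 2, which is closed to 3 with [Bn2NH2][OCOCF3] as in step 1.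

Step 3 is the second: it is the proposed new annulation, and the α-branched enal may form the Breslow intermediate slowly while 5 may undergo Stetter addition or oligomerise. The fallback uses known chemistry, sets out from 4 (with 5 as the source of the side chain) and comes back at 7.
- Compound 5 is treated with HBr and then ethylene glycol to give 2-(2-bromoethyl)-2-pentyl-1,3-dioxolane F3.
- Mg in THF converts F3 into [2-(2-pentyl-1,3-dioxolan-2-yl)ethyl]magnesium bromide F4.
- F4 adds 1,4 to 4 (CuBr·SMe2 cat., TMSCl, THF, −78 °C) on the convex face, giving the trimethylsilyl enol ether F5 with C12 set trans to C7.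
- Ozonolysis (O3, CH2Cl2, −78 °C; PPh3) cleaves the enol ether to the 11-ketone F6.
- PPTS in acetone exchanges the dioxolane and gives the 1,5-diketone F7.
- Intramolecular McMurry coupling (TiCl3, Zn(Cu), DME, reflux, high dilution) joins C11 and C15 to give 7.

Step 6 is the third: ozone may also attack the C5=C6 alkene. The fallback sets out from 10 and comes back at 12, with the chemoselectivity decided by a peracid instead of ozone. mCPBA (1.0 equiv, NaHCO3, CH2Cl2, −20 °C) epoxidises only the tetrasubstituted alkene, on the face of H-12, to give the 11,15-epoxide F8. H5IO6 in THF–H2O at 0 °C then opens and cleaves the epoxide to the 11,15-diketone 12.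

**Further compounds**
F1 | step 1 | 3-(1,3-dioxolan-2-yl)propanal | O=CCCC1OCCO1
F2 | step 1 | (2S,3S)-5-(1,3-dioxolan-2-yl)-2-(1,3-dioxolan-2-ylmethyl)-3-hydroxypentanal | O1CCOC1C[C@H](C=O)[C@@H](O)CCC1OCCO1
F3 | step 3 | 2-(2-bromoethyl)-2-pentyl-1,3-dioxolane | CCCCCC1(CCBr)OCCO1
F4 | step 3 | [2-(2-pentyl-1,3-dioxolan-2-yl)ethyl]magnesium bromide | CCCCCC1(CC[Mg]Br)OCCO1
F5 | step 3 | trimethylsilyl enol ether (2R,3aR,4R,6aS)-2-methoxy-4-[2-(2-pentyl-1,3-dioxolan-2-yl)ethyl]-5-[(trimethylsilyloxy)methylidene]hexahydro-2H-cyclopenta[b]furan (E/Z mixture) | C[Si](C)(C)OC=C1C[C@@H]2O[C@@H](OC)C[C@@H]2[C@H]1CCC1(CCCCC)OCCO1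
F6 | step 3 | 11-ketone (2R,3aR,4R,6aS)-2-methoxy-4-[2-(2-pentyl-1,3-dioxolan-2-yl)ethyl]hexahydro-2H-cyclopenta[b]furan-5-one | O=C1C[C@@H]2O[C@@H](OC)C[C@@H]2[C@H]1CCC1(CCCCC)OCCO1
F7 | step 3 | 1,5-diketone (2R,3aR,4R,6aS)-2-methoxy-4-(3-oxooctyl)hexahydro-2H-cyclopenta[b]furan-5-one | O=C1C[C@@H]2O[C@@H](OC)C[C@@H]2[C@H]1CCC(=O)CCCCC
F8 | step 6 | 11,15-epoxide of 10 (oxygen on the face of H-12) | CCCCC[C@@]12O[C@@]13C[C@H](O)[C@H](C/C=C\CCCC(=O)O)[C@H]3CC2
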